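The nine-membered oxacycle (O–C3–C4=C5–C6–C7–C8–C9–C10, germacrane numbering) is disconnected at C7–C8. Its precursor already holds both five-membered rings: a 3(2H)-furanone carrying a CH2CHO arm on C10 and, joined to it through the Z-C4=C5 alkene, a 3-(bromomethyl)butenolide that is the future lactone. One chromium-mediated intramolecular allylation then closes the last ring, sets C7 and C8, and shifts the butenolide double bond into the exocyclic C11=C13 methylene. The step exploits the homoallylic relation between the C8 carbinol and the α-methylene lactone: C8 is bonded to C7, the γ-carbon of the 2-carbonyl allyl unit C13–C11–C7.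

Key step: step 13

Remark: atoms are numbered as in germacranolides (C1 ketone, C2=C3 furanone alkene, C4=C5, C6 lactone CH–O, C7, C8 ester carbinol, C9, C10 quaternary, C11=C13 methylene, C12 lactone carbonyl, C14 methyl, C15 CH2O); carbon building blocks are numbered as reactants, and metalated species generated in a first operation of a step carry their own numbers as intermediates that are not isolated.

Step 1
Reactants: 1 tert-butyldiphenyl(prop-2-yn-1-yloxy)silane; 2 acrolein
Product: 4 (R)-6-[(tert-butyldiphenylsilyl)oxy]hex-1-en-4-yn-3-ol, via alkynylzinc 3 (not isolated)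
Conditions: Me2Zn, (S,S)-ProPhenol [2,6-bis{[(S)-2-(hydroxydiphenylmethyl)pyrrolidin-1-yl]methyl}-4-methylphenol] (10 mol%), Ph3P=O (20 mol%), toluene, 0 °C; then 2, 4 °C; aq. NH4Cl
Reagents that add atoms: none
Why: The alkynylzinc 3 adds 1,2 to the enal inside the chiral dinuclear zinc–ProPhenol complex (catalytic asymmetric alkynylation of an aldehyde), the (S,S)-ligand being expected, by analogy with other enals, to expose the aldehyde face that gives the R carbinol at C6 (the antipodal ligand would be taken if a Mosher ester check showed otherwise).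

Step 2
Reactants: 4 (R)-6-[(tert-butyldiphenylsilyl)oxy]hex-1-en-4-yn-3-ol
Product: 6 (3R,4Z)-6-[(tert-butyldiphenylsilyl)oxy]-5-iodohexa-1,4-dien-3-ol, via alkenylaluminate 5 (not isolated)
Conditions: NaAlH2(OCH2CH2OMe)2 (Red-Al), THF, 0 °C; then I2, −78 to 0 °C
Reagents that add atoms: iodine, [I][I]
Why: Hydroxyl-directed trans-hydroalumination of the propargylic alcohol (the alkoxide-bound aluminium hydride delivers H to C5 and aluminium to C4, giving the five-membered aluminate 5) followed by iodinolysis of the C–Al bond with retention fixes the C4=C5 geometry with iodine cis to C6 (Z), leaves the isolated vinyl group and the C6 centre untouched, and is the standard route to (Z)-3-iodoallylic alcohols.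

Step 3
Reactants: 6 (3R,4Z)-6-[(tert-butyldiphenylsilyl)oxy]-5-iodohexa-1,4-dien-3-ol
Product: 7 tert-butyl{[(2Z,4R)-2-iodo-4-(triethylsilyloxy)hexa-2,5-dien-1-yl]oxy}diphenylsilane
Conditions: Et3SiCl, imidazole, CH2Cl2, 0 °C
Reagents that add atoms: chlorotriethylsilane, CC[Si](Cl)(CC)CC
Why: Standard silylation of the secondary alcohol; the triethylsilyl ether masks the C6 oxygen so that it cannot add to the ynone formed in step 8, and it can later be removed without touching the primary tert-butyldiphenylsilyl ether.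

Step 4
Reactants: 8 (2S,5S)-2-tert-butyl-5-methyl-1,3-dioxolan-4-one; 9 allyl bromide
Product: 11 (2S,5R)-5-allyl-2-tert-butyl-5-methyl-1,3-dioxolan-4-one, via lithium enolate 10 (not isolated)
Conditions: LiN(iPr)2, THF, −78 °C; then 9, −78 to −30 °C
Reagents that add atoms: none
Why: Enolate alkylation with self-regeneration of the stereocentre: the acetal tert-butyl group blocks one face of enolate 10, so allyl bromide enters trans to it and takes the place of the former hydrogen, which sets the quaternary C10 centre (R in the target) with overall retention.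

Step 5
Reactants: 11 (2S,5R)-5-allyl-2-tert-butyl-5-methyl-1,3-dioxolan-4-one
Product: 13 (2S,5R)-2-tert-butyl-5-(2,2-dimethoxyethyl)-5-methyl-1,3-dioxolan-4-one, via aldehyde 12 (not isolated)
Conditions: O3, CH2Cl2/MeOH, −78 °C; Me2S; then HC(OMe)3, pyridinium p-toluenesulfonate (cat.), MeOH, rt
Reagents that add atoms: ozone, [O-][O+]=O (carbonyl oxygen of 12); trimethyl orthoformate, COC(OC)OC (both methoxy groups of 13)
Why: Ozonolysis of the only alkene with reductive work-up gives aldehyde 12, which is acetalised in the same flask by acid-catalysed exchange with trimethyl orthoformate, so that C8 is carried at the aldehyde oxidation level through the organometallic steps while the quaternary centre cannot epimerise.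

Step 6
Reactants: 13 (2S,5R)-2-tert-butyl-5-(2,2-dimethoxyethyl)-5-methyl-1,3-dioxolan-4-one
Product: 14 (R)-2-hydroxy-N,4,4-trimethoxy-N,2-dimethylbutanamide
Conditions: MeNH(OMe)·HCl, iPrMgCl, THF, −20 to 0 °C
Reagents that add atoms: N,O-dimethylhydroxylamine hydrochloride, CNOC.Cl
Why: Aminolysis of the activated dioxolanone carbonyl by the chloromagnesium amide of N,O-dimethylhydroxylamine opens the ring, the hemiacetal alkoxide loses pivalaldehyde, and the Weinreb amide with a free tertiary hydroxyl results with C10 untouched.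

Step 7
Reactants: 14 (R)-2-hydroxy-N,4,4-trimethoxy-N,2-dimethylbutanamide; 15 ethynylmagnesium bromide
Product: 16 (R)-4-hydroxy-6,6-dimethoxy-4-methylhex-1-yn-3-one
Conditions: 15 (3.5 equiv), THF, 0 °C; aq. NH4Cl
Reagents that add atoms: none
Why: Weinreb ketone synthesis: the first equivalent of the alkynyl Grignard reagent deprotonates the hydroxyl, the second adds to the amide, and the magnesium-chelated tetrahedral intermediate survives until work-up, so the terminal ynone forms without over-addition.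

Step 8
Reactants: 7 tert-butyl{[(2Z,4R)-2-iodo-4-(triethylsilyloxy)hexa-2,5-dien-1-yl]oxy}diphenylsilane; 16 (R)-4-hydroxy-6,6-dimethoxy-4-methylhex-1-yn-3-one
Product: 17 (3R,7E,9R)-7-{[(tert-butyldiphenylsilyl)oxy]methyl}-3-hydroxy-1,1-dimethoxy-3-methyl-9-[(triethylsilyl)oxy]undeca-7,10-dien-5-yn-4-one
Conditions: Pd(PPh3)2Cl2 (5 mol%), CuI (10 mol%), Et3N, THF, rt
Reagents that add atoms: none
Why: Sonogashira coupling of the vinyl iodide with the terminal alkyne forms the C3–C4 bond with retention of the alkene geometry (C3 cis to C6); triethylamine is used because secondary amines would add to the ynone, and any hydroxy-ynone that already cyclises under the copper salt converges on 18 in the next step.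

Step 9
Reactants: 17 (3R,7E,9R)-7-{[(tert-butyldiphenylsilyl)oxy]methyl}-3-hydroxy-1,1-dimethoxy-3-methyl-9-[(triethylsilyl)oxy]undeca-7,10-dien-5-yn-4-one
Product: 19 (R)-5-{(2Z,4R)-1-[(tert-butyldiphenylsilyl)oxy]-4-hydroxyhexa-2,5-dien-2-yl}-2-(2,2-dimethoxyethyl)-2-methylfuran-3(2H)-one, via silyl ether 18 (not isolated)
Conditions: Ph3PAuCl (5 mol%), AgOTf (5 mol%), CH2Cl2, rt; then pyridine, HF·pyridine, THF, 0 °C
Reagents that add atoms: none
Why: Carbophilic activation of the ynone by cationic monovalent gold triggers 5-endo-dig attack of the tertiary C10 hydroxyl on C3 (intramolecular hydroalkoxylation, equivalent to an oxa-Michael addition) and protodeauration gives the 3(2H)-furanone 18, after which pyridine deactivates the gold and buffered HF cleaves only the secondary triethylsilyl ether, leaving the dimethyl acetal and the primary tert-butyldiphenylsilyl ether.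

Step 10
Reactants: 19 (R)-5-{(2Z,4R)-1-[(tert-butyldiphenylsilyl)oxy]-4-hydroxyhexa-2,5-dien-2-yl}-2-(2,2-dimethoxyethyl)-2-methylfuran-3(2H)-one; 20 2-(bromomethyl)acrylic acid
Product: 21 (3R,4Z)-6-[(tert-butyldiphenylsilyl)oxy]-5-[(R)-5-(2,2-dimethoxyethyl)-5-methyl-4-oxo-4,5-dihydrofuran-2-yl]hexa-1,4-dien-3-yl 2-(bromomethyl)acrylate
Conditions: DCC, DMAP (5 mol%), CH2Cl2, 0 °C
Reagents that add atoms: none
Why: Steglich esterification of the secondary bis-allylic alcohol proceeds with retention at C6, and the catalytic amount of DMAP at low temperature limits attack on the allylic bromide of the acid.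

Step 11
Reactants: 21 (3R,4Z)-6-[(tert-butyldiphenylsilyl)oxy]-5-[(R)-5-(2,2-dimethoxyethyl)-5-methyl-4-oxo-4,5-dihydrofuran-2-yl]hexa-1,4-dien-3-yl 2-(bromomethyl)acrylate
Product: 22 (R)-5-{(Z)-1-[(S)-4-(bromomethyl)-5-oxo-2,5-dihydrofuran-2-yl]-3-[(tert-butyldiphenylsilyl)oxy]prop-1-en-2-yl}-2-(2,2-dimethoxyethyl)-2-methylfuran-3(2H)-one
Conditions: second-generation Grubbs catalyst RuCl2(=CHPh)(PCy3)(H2IMes) (10 mol%), CH2Cl2, 40 °C
Reagents that add atoms: none
Why: Ring-closing metathesis between the C6 vinyl group and the 1,1-disubstituted acrylate alkene (ethylene lost) gives the butenolide, the trisubstituted conjugated C4=C5 alkene and the allylic bromide being inert to the ruthenium carbene, so the lactone ring of the target is in place before the macrocycle and C6 is not touched.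

Step 12
Reactants: 22 (R)-5-{(Z)-1-[(S)-4-(bromomethyl)-5-oxo-2,5-dihydrofuran-2-yl]-3-[(tert-butyldiphenylsilyl)oxy]prop-1-en-2-yl}-2-(2,2-dimethoxyethyl)-2-methylfuran-3(2H)-one
Product: 23 2-[(R)-5-{(Z)-1-[(S)-4-(bromomethyl)-5-oxo-2,5-dihydrofuran-2-yl]-3-[(tert-butyldiphenylsilyl)oxy]prop-1-en-2-yl}-2-methyl-3-oxo-2,3-dihydrofuran-2-yl]acetaldehyde
Conditions: CF3CO2H, H2O, CH2Cl2, 0 °C; used at once
Reagents that add atoms: water, O
Why: Mild aqueous acid hydrolyses the dimethyl acetal to the aldehyde while the tert-butyldiphenylsilyl ether, the allylic bromide and both five-membered rings survive, and the base-free conditions avoid β-elimination of the furanone oxygen and deprotonation at C6.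

Step 13
Reactants: 23 2-[(R)-5-{(Z)-1-[(S)-4-(bromomethyl)-5-oxo-2,5-dihydrofuran-2-yl]-3-[(tert-butyldiphenylsilyl)oxy]prop-1-en-2-yl}-2-methyl-3-oxo-2,3-dihydrofuran-2-yl]acetaldehyde
Product: 25 (4Z,6S,7S,8R,10R)-15-[(tert-butyldiphenylsilyl)oxy]-8-hydroxy-1-oxo-3,10-epoxygermacra-2,4,11(13)-trien-12,6-olide, via allylchromium 24 (not isolated)
Conditions: CrCl2 (10 equiv), THF, rt, 23 added over 10 h to a final 0.002 M; aq. NH4Cl
Reagents that add atoms: none
Why: Two equivalents of divalent chromium reduce the allylic C13–Br bond to the trivalent allylchromium 24, which binds the C8 aldehyde and delivers its γ-carbon C7 through a six-membered chair (Zimmerman–Traxler) transition state, an intramolecular Nozaki–Hiyama–Kishi allylation (SE2′) that also moves the double bond to C11=C13. The closest known reactions are the chromium-mediated additions of 3-(bromomethyl)furan-2(5H)-ones to aldehydes and the medium-ring closures of ω-formyl 2-(bromomethyl)acrylates. The nine-membered oxacycle closes by 9-exo-trig addition to the carbonyl (the aldehyde oxygen stays outside the ring), and no other ring is formed. C7 is set by the resident C6 centre, the aldehyde chain being expected to reach the butenolide face opposite the C6 alkenyl group so that the lactone becomes trans-fused; C8 is set by the chair in which C9 is equatorial, and the ring-fixed E-type allyl geometry then gives the anti (7S,8R) pair. The step needs γ- over α-attack (normal for allylchromium), aldehyde over ketone or lactone carbonyls (allylchromium reagents are aldehyde-selective), and ring closure over oligomerisation, which high dilution and the turn imposed by the Z-alkene and the furanone should secure.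

Step 14
Reactants: 25 (4Z,6S,7S,8R,10R)-15-[(tert-butyldiphenylsilyl)oxy]-8-hydroxy-1-oxo-3,10-epoxygermacra-2,4,11(13)-trien-12,6-olide; 26 (E)-but-2-enoic anhydride (crotonic anhydride)
Product: 27 (4Z,6S,7S,8R,10R)-8-[(E)-but-2-enoyloxy]-15-[(tert-butyldiphenylsilyl)oxy]-1-oxo-3,10-epoxygermacra-2,4,11(13)-trien-12,6-olide
Conditions: 26, DMAP (0.2 equiv), iPr2NEt, CH2Cl2, 0 °C
Reagents that add atoms: none
Why: DMAP-catalysed acylation of the hindered secondary C8 hydroxyl with the preformed (E)-anhydride proceeds with retention at C8 and, unlike the acid chloride with amine base, without deconjugation of the crotonyl group through a vinylketene.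

Step 15
Reactants: 27 (4Z,6S,7S,8R,10R)-8-[(E)-but-2-enoyloxy]-15-[(tert-butyldiphenylsilyl)oxy]-1-oxo-3,10-epoxygermacra-2,4,11(13)-trien-12,6-olide
Product: 28 (4Z,6S,7S,8R,10R)-8-[(E)-but-2-enoyloxy]-15-hydroxy-1-oxo-3,10-epoxygermacra-2,4,11(13)-trien-12,6-olide (target)
Conditions: HF·pyridine, pyridine, THF, 0 °C to rt
Reagents that add atoms: none
Why: Fluoride-mediated cleavage of the primary silyl ether under buffered, weakly acidic conditions frees the C15 hydroxyl without acyl migration or conjugate addition to the α-methylene lactone, the furanone or the crotonate.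

Compound list
1 | tert-butyldiphenyl(prop-2-yn-1-yloxy)silane | C#CCO[Si](c1ccccc1)(c1ccccc1)C(C)(C)C | starting material
2 | acrolein (prop-2-enal) | C=CC=O | starting material
3 | methyl{3-[(tert-butyldiphenylsilyl)oxy]prop-1-yn-1-yl}zinc | C[Zn]C#CCO[Si](c1ccccc1)(c1ccccc1)C(C)(C)C | intermediate
4 | (R)-6-[(tert-butyldiphenylsilyl)oxy]hex-1-en-4-yn-3-ol | C=C[C@@H](O)C#CCO[Si](c1ccccc1)(c1ccccc1)C(C)(C)C | intermediate
5 | sodium cyclic alkenylaluminate of 4 (aluminium on C4 and on the C6 oxygen, two 2-methoxyethoxy ligands) | C=C[C@H]1O[Al-](OCCOC)(OCCOC)C(CO[Si](c2ccccc2)(c2ccccc2)C(C)(C)C)=C1.[Na+] | intermediate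
6 | (3R,4Z)-6-[(tert-butyldiphenylsilyl)oxy]-5-iodohexa-1,4-dien-3-ol | C=C[C@@H](O)/C=C(\I)CO[Si](c1ccccc1)(c1ccccc1)C(C)(C)C | intermediate
7 | tert-butyl{[(2Z,4R)-2-iodo-4-(triethylsilyloxy)hexa-2,5-dien-1-yl]oxy}diphenylsilane | C=C[C@@H](O[Si](CC)(CC)CC)/C=C(\I)CO[Si](c1ccccc1)(c1ccccc1)C(C)(C)C | intermediate
8 | (2S,5S)-2-tert-butyl-5-methyl-1,3-dioxolan-4-one (cis acetal of (S)-lactic acid and pivalaldehyde) | C[C@@H]1O[C@H](C(C)(C)C)OC1=O | starting material
9 | allyl bromide | C=CCBr | starting material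
10 | lithium enolate of 8 | [Li]OC1=C(C)O[C@H](C(C)(C)C)O1 | intermediate
11 | (2S,5R)-5-allyl-2-tert-butyl-5-methyl-1,3-dioxolan-4-one | C[C@]1(CC=C)O[C@H](C(C)(C)C)OC1=O | intermediate
12 | 2-[(2S,4R)-2-tert-butyl-4-methyl-5-oxo-1,3-dioxolan-4-yl]acetaldehyde | C[C@]1(CC=O)O[C@H](C(C)(C)C)OC1=O | intermediate
13 | (2S,5R)-2-tert-butyl-5-(2,2-dimethoxyethyl)-5-methyl-1,3-dioxolan-4-one | C[C@]1(CC(OC)OC)O[C@H](C(C)(C)C)OC1=O | intermediate
14 | (R)-2-hydroxy-N,4,4-trimethoxy-N,2-dimethylbutanamide | C[C@@](O)(CC(OC)OC)C(=O)N(C)OC | intermediate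
15 | ethynylmagnesium bromide | C#C[Mg]Br | starting material
16 | (R)-4-hydroxy-6,6-dimethoxy-4-methylhex-1-yn-3-one | C#CC(=O)[C@](C)(O)CC(OC)OC | intermediate
17 | (3R,7E,9R)-7-{[(tert-butyldiphenylsilyl)oxy]methyl}-3-hydroxy-1,1-dimethoxy-3-methyl-9-[(triethylsilyl)oxy]undeca-7,10-dien-5-yn-4-one | C=C[C@@H](O[Si](CC)(CC)CC)/C=C(CO[Si](c1ccccc1)(c1ccccc1)C(C)(C)C)\C#CC(=O)[C@](C)(O)CC(OC)OC | intermediate
18 | (R)-5-{(2Z,4R)-1-[(tert-butyldiphenylsilyl)oxy]-4-[(triethylsilyl)oxy]hexa-2,5-dien-2-yl}-2-(2,2-dimethoxyethyl)-2-methylfuran-3(2H)-one | C=C[C@@H](O[Si](CC)(CC)CC)/C=C(CO[Si](c1ccccc1)(c1ccccc1)C(C)(C)C)\C1=CC(=O)[C@@](C)(CC(OC)OC)O1 | intermediate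
19 | (R)-5-{(2Z,4R)-1-[(tert-butyldiphenylsilyl)oxy]-4-hydroxyhexa-2,5-dien-2-yl}-2-(2,2-dimethoxyethyl)-2-methylfuran-3(2H)-one | C=C[C@@H](O)/C=C(CO[Si](c1ccccc1)(c1ccccc1)C(C)(C)C)\C1=CC(=O)[C@@](C)(CC(OC)OC)O1 | intermediate
20 | 2-(bromomethyl)acrylic acid | C=C(CBr)C(=O)O | starting material
21 | (3R,4Z)-6-[(tert-butyldiphenylsilyl)oxy]-5-[(R)-5-(2,2-dimethoxyethyl)-5-methyl-4-oxo-4,5-dihydrofuran-2-yl]hexa-1,4-dien-3-yl 2-(bromomethyl)acrylate | C=C[C@@H](OC(=O)C(=C)CBr)/C=C(CO[Si](c1ccccc1)(c1ccccc1)C(C)(C)C)\C1=CC(=O)[C@@](C)(CC(OC)OC)O1 | intermediate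
22 | (R)-5-{(Z)-1-[(S)-4-(bromomethyl)-5-oxo-2,5-dihydrofuran-2-yl]-3-[(tert-butyldiphenylsilyl)oxy]prop-1-en-2-yl}-2-(2,2-dimethoxyethyl)-2-methylfuran-3(2H)-one | BrCC1=C[C@@H](OC1=O)/C=C(CO[Si](c2ccccc2)(c2ccccc2)C(C)(C)C)\C2=CC(=O)[C@@](C)(CC(OC)OC)O2 | intermediate
23 | 2-[(R)-5-{(Z)-1-[(S)-4-(bromomethyl)-5-oxo-2,5-dihydrofuran-2-yl]-3-[(tert-butyldiphenylsilyl)oxy]prop-1-en-2-yl}-2-methyl-3-oxo-2,3-dihydrofuran-2-yl]acetaldehyde | BrCC1=C[C@@H](OC1=O)/C=C(CO[Si](c2ccccc2)(c2ccccc2)C(C)(C)C)\C2=CC(=O)[C@@](C)(CC=O)O2 | intermediate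
24 | allylchromium dichloride of 23 (trivalent chromium on C13 in place of bromine) | Cl[Cr](Cl)CC1=C[C@@H](OC1=O)/C=C(CO[Si](c2ccccc2)(c2ccccc2)C(C)(C)C)\C2=CC(=O)[C@@](C)(CC=O)O2 | intermediate
25 | (4Z,6S,7S,8R,10R)-15-[(tert-butyldiphenylsilyl)oxy]-8-hydroxy-1-oxo-3,10-epoxygermacra-2,4,11(13)-trien-12,6-olide | C=C1C(=O)O[C@H]2/C=C(/CO[Si](c3ccccc3)(c3ccccc3)C(C)(C)C)C3=CC(=O)[C@@](C)(C[C@@H](O)[C@H]12)O3 | intermediate
26 | (E)-but-2-enoic anhydride (crotonic anhydride) | C/C=C/C(=O)OC(=O)/C=C/C | starting material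
27 | (4Z,6S,7S,8R,10R)-8-[(E)-but-2-enoyloxy]-15-[(tert-butyldiphenylsilyl)oxy]-1-oxo-3,10-epoxygermacra-2,4,11(13)-trien-12,6-olide | C=C1C(=O)O[C@H]2/C=C(/CO[Si](c3ccccc3)(c3ccccc3)C(C)(C)C)C3=CC(=O)[C@@](C)(C[C@@H](OC(=O)/C=C/C)[C@H]12)O3 | intermediate
28 | (4Z,6S,7S,8R,10R)-8-[(E)-but-2-enoyloxy]-15-hydroxy-1-oxo-3,10-epoxygermacra-2,4,11(13)-trien-12,6-olide | C=C1C(=O)O[C@H]2/C=C(/CO)C3=CC(=O)[C@@](C)(C[C@@H](OC(=O)/C=C/C)[C@H]12)O3 | target

Total step count: 15. Longest linear sequence: 12 steps (from 8 through steps 4 to 15); the branch from 1 joins at step 8 after 3 steps.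

Steps most likely to fail

Step 13. The ring closure may pass through the alternative transition-state geometry (aldehyde chain axial, or a boat), that is, with poor facial selectivity at the aldehyde, which would invert C8. The fallback sets out from 23: the same chromium closure is run and the C8-epimeric alcohol, (4Z,6S,7S,8S,10R)-15-[(tert-butyldiphenylsilyl)oxy]-8-hydroxy-1-oxo-3,10-epoxygermacra-2,4,11(13)-trien-12,6-olide F1, is not discarded. It is esterified under Mitsunobu conditions with (E)-but-2-enoic acid (PPh3, diisopropyl azodicarboxylate, toluene, 0 °C), which installs the crotonate with inversion at C8 instead of acylating with retention. The route is rejoined at 27, and step 14 is skipped for this material.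

Step 1. Acrolein may polymerise under the zinc alkoxide conditions, or the enantioselectivity of the alkynylide addition may erode. The fallback sets out from 1 and 2. Alkyne 1 is deprotonated with n-BuLi (THF, −78 °C) to the lithium acetylide F2, which adds to 2 to give the racemic alcohol 6-[(tert-butyldiphenylsilyl)oxy]hex-1-en-4-yn-3-ol F3. A lipase (Candida antarctica lipase B, immobilised) with vinyl acetate in hexane then acylates the R enantiomer selectively (large alkynyl group, medium vinyl group) to give (R)-6-[(tert-butyldiphenylsilyl)oxy]hex-1-en-4-yn-3-yl acetate F4, which is separated from the unreacted S alcohol. Methanolysis (K2CO3, MeOH, 0 °C) returns the route to 4.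

Step 8. The terminal hydroxy-ynone 16 may cyclise on itself or oligomerise under amine and copper before it couples. The fallback sets out from 7 and 14 and forms the ynone only after the C3–C4 bond exists. Iodide 7 is coupled with ethynyltrimethylsilane (Pd(PPh3)2Cl2, CuI, Et3N) to give tert-butyl{[(2E,4R)-4-(triethylsilyloxy)-2-[(trimethylsilyl)ethynyl]hexa-2,5-dien-1-yl]oxy}diphenylsilane F5. The alkyne is freed (K2CO3, MeOH, 0 °C) to give tert-butyl{[(2E,4R)-2-ethynyl-4-(triethylsilyloxy)hexa-2,5-dien-1-yl]oxy}diphenylsilane F6, which is deprotonated with n-BuLi (THF, −78 °C) to the lithium acetylide F7. An excess of F7 (2.2 equiv, the first equivalent serving as base for the tertiary hydroxyl and being recovered as F6) acylates Weinreb amide 14, and the route is rejoined at 17.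

Further compounds
F1 | step 13 | (4Z,6S,7S,8S,10R)-15-[(tert-butyldiphenylsilyl)oxy]-8-hydroxy-1-oxo-3,10-epoxygermacra-2,4,11(13)-trien-12,6-olide | C=C1C(=O)O[C@H]2/C=C(/CO[Si](c3ccccc3)(c3ccccc3)C(C)(C)C)C3=CC(=O)[C@@](C)(C[C@H](O)[C@H]12)O3
F2 | step 1 | lithium acetylide of 1 | [Li]C#CCO[Si](c1ccccc1)(c1ccccc1)C(C)(C)C
F3 | step 1 | racemic 6-[(tert-butyldiphenylsilyl)oxy]hex-1-en-4-yn-3-ol | C=CC(O)C#CCO[Si](c1ccccc1)(c1ccccc1)C(C)(C)C
F4 | step 1 | (R)-6-[(tert-butyldiphenylsilyl)oxy]hex-1-en-4-yn-3-yl acetate | C=C[C@@H](OC(C)=O)C#CCO[Si](c1ccccc1)(c1ccccc1)C(C)(C)C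
F5 | step 8 | tert-butyl{[(2E,4R)-4-(triethylsilyloxy)-2-[(trimethylsilyl)ethynyl]hexa-2,5-dien-1-yl]oxy}diphenylsilane | C=C[C@@H](O[Si](CC)(CC)CC)/C=C(CO[Si](c1ccccc1)(c1ccccc1)C(C)(C)C)\C#C[Si](C)(C)C
F6 | step 8 | tert-butyl{[(2E,4R)-2-ethynyl-4-(triethylsilyloxy)hexa-2,5-dien-1-yl]oxy}diphenylsilane | C=C[C@@H](O[Si](CC)(CC)CC)/C=C(CO[Si](c1ccccc1)(c1ccccc1)C(C)(C)C)\C#C
F7 | step 8 | lithium acetylide of F6 | C=C[C@@H](O[Si](CC)(CC)CC)/C=C(CO[Si](c1ccccc1)(c1ccccc1)C(C)(C)C)\C#C[Li]
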